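**Two streams.** Product, I took it, reached the flask through intermediate, so I counted the two together as S. I took S to be fed from the starting material A at a first-order rate κA, and the rest of A to go to homo dimer V. Epsilon and delta, at 6.7 mol% and 15 mol%, last read S = 14.8 % and 15.8 %, close for so wide a change of loading, so I pooled them for the flask at the same 0.050 M.

| flask | starting material | free catalyst | remark | time |
|---|---|---|---|---|
| epsilon | 0.050 M | 6.7 mol% | run made earlier |  |
| delta | 0.050 M | 15 mol% | run made earlier |  |
| gamma | 0.025 M | 10 mol% | run made earlier |  |
| flask | 0.050 M | 10 mol% |  | 4.0 min |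

- epsilon (time / min: product / %, intermediate / %): 0.417: 0.3, 2.1; 0.667: 1.2, 4.9; 1.00: 3.0, 5.0; 2.00: 7.6, 4.3; 3.00: 9.4, 1.4; 5.00: 12.7, 2.1
- delta (time / min: product / %, intermediate / %): 0.417: 0, 3.2; 0.667: 2.7, 3.5; 1.00: 3.4, 3.3; 2.00: 7.6, 1.6; 3.00: 10.4, 3.2; 5.00: 14.8, 1.0
- gamma (time / min: product / %, intermediate / %): 1.00: 0.7, 7.0; 2.00: 6.1, 10.1; 3.00: 11.4, 7.8; 4.00: 13.8, 8.0; 5.00: 15.6, 4.8

(standard deviation of a reading: 1 percentage point)

- the product in the flask at 4.0 min, as a percentage of the starting material charged
- the intermediate in the flask at 4.0 min, as a percentage of the starting material charged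
- the starting material in the flask at 4.0 min, as a percentage of the starting material charged
- the homo dimer in the flask at 4.0 min, as a percentage of the starting material charged

- a species is counted by the starting material in it: one homo dimer counts as two

**The constant.** Pooled S at 0.667 min, divided by that time, gave κ = 0.0922 min⁻¹, the feed constant, the fraction of the charge entering S per minute at full A.

**Two extremes.** If A never fell, S in the flask at 4.0 min would stand at 36.9 %, with V nil. If A dimerised at once, S would stop rising and A would be nil. The pooled readings at 3.00 min and 5.00 min lie between: S averaged 13.8 % and rose at 0.0155 min⁻¹.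

**The mean.** Replacing the curve by its mean over that window, I put A at 4.0 min at slope over κ, 16.8 %. The balance then left V at 69.4 %, and S split into 1.93 % intermediate and 11.8 % product. Both means push my A high: A was already falling while κ was read, and the mean of a falling, flattening curve over a window lies above its value at the centre. The scatter of 1 percentage point weighs heavily on so small a slope.

**The result.** The forecast gave 12 %, 2 %, 50 % and 36 % for product, intermediate, starting material and homo dimer, expecting “a higher-order side drain of starting material into homo dimer”, with more A than mine. The flask gave 12.6 %, 2.38 %, 15.1 % and 69.5 %, in the same order.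

    free catalyst + intermediate → free catalyst + product (k = 3.90 M⁻¹ s⁻¹)
    free catalyst + product → spent catalyst (k = 0.0720 M⁻¹ s⁻¹)
    2 starting material → homo dimer (k = 0.170 M⁻¹ s⁻¹)
    starting material → intermediate (k = 0.00180 s⁻¹)
    free catalyst ⇌ dormant form (K = 1.40, k = 0.00100 s⁻¹)

Dimerisation used starting material at 9.44 times the feed rate at the charge, and at 1.4 times at 4.00 min. By 2.00 min it had 87 % of its turnover up to 4.0 min behind it.

For the neighbouring flask, the same charge read at 2.5 min, the pooled slope between 2.00 min and 3.00 min over κ gives 17.9 % starting material; the computed value is higher, 23.6 %.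

(The earlier runs and the new flask come from a simulation with made-up constants; scatter was added.)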